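The coupling partner left over in a flask gauges the target made: each bit spent splits between two steps, in a ratio set by how much partner stands.

    substrate + coupling partner → target (k1 = 247 L mol⁻¹ s⁻¹)
    substrate + 2 coupling partner → side product (k2 = 1.41 × 10⁵ L² mol⁻² s⁻¹)
    2 substrate → homo dimer (k3 = 54.6 L mol⁻¹ s⁻¹)

common to all: substrate 2.0 mM (fed, over 10 s); time 15 s
- Friday's: coupling partner 0.800 equiv; the fed solution adds 0.10 times the starting volume
- Sunday's: coupling partner 1.20 equiv; the fed solution adds 0.10 times the starting volume
- Wednesday's: coupling partner 2.00 equiv; the fed solution adds 0.10 times the starting volume

- amount of target at the end, in percent of the substrate charged for Friday's, Sunday's, Wednesday's, in this order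
- the course of these numbers from the first flask to the last (falls all the way / hardly changes / rises all the way / falls, then rises / rises, then falls)

- in percentages every species weighs as the substrate in it: one homo dimer counts as two
- two of one species on the left: rate k times its square, two consumed each time
- charges are per starting volume, the dose included; the dosed solution carries all of it
- "hardly changes" means that all values lie within two and a half points (for a concentration: within two and a half percent of the largest)
- run time (Friday's): 15 s

Steps 1 and 2 both carry [substrate], so it cancels from their ratio, and step 2 over step 1 is [coupling partner] divided by k1/k2. That divisor is the crossover concentration, 1.75 mM, where the two steps run equally (a selectivity factor of 1). A turn of step 2 spends two partners, so with h = 0.876 mM, half of the crossover, summing over the partner spent gives: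

target made = h · ln[(h + partner charged) / (h + partner left)]

The feed's thinning (0.10 of the starting volume) is ignored, so each ceiling below is an estimate, not a strict bound. Setting the partner left to 0 gives a ceiling:

Friday's: 1.60 mM charged, ceiling 45.5 %

Sunday's: 2.40 mM charged, ceiling 57.8 %

 In Wednesday's flask substrate is the limiting reagent. Partner spent is target plus twice side product, so at 2.00 equiv, with the substrate taken as going through steps 1 and 2 to the end, the partner left equals the target. One Newton step from 1.00 mM, with 4.00 mM charged, gives:

Wednesday's: 0.889 mM left, ceiling 44.4 %

A floor follows for Wednesday's flask. Partner stays above that level, so the time constant of substrate is at most 3.02 s. The feed then holds [substrate] under 0.605 mM. The dimer's pull there, 0.0660 s⁻¹, is weaker than the 0.331 s⁻¹ of steps 1 and 2, so it is ignored. After the feed, at most 5.78 % of the substrate remains, which gives: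

Wednesday's floor: 38.7 %

In Friday's and Sunday's flasks partner itself thins out, the time constant stretches, and the hand finds no floor.

The forecast gave 40 %, 47 % and 46 %, rises, then falls, holding that “the second-order partner term diverts more substrate to the side product”; its first two lie under their ceilings, its third just above Wednesday's.

The flasks give 40.2 %, 46.6 % and 43.3 %, rises, then falls, with Wednesday's inside its bracket.

The reaction of substrate + 2 coupling partner to side product is the main reason for Wednesday's figure: with it switched off that flask gives 95.4 % instead of 43.3 %. Wednesday's charge starts at 2.29 times the crossover. Put into the gauge, Wednesday's leftover of 25 % of its charge gives 41.7 % against 43.3 %, and Sunday's leftover of 12 % gives 45.4 % against 46.6 %.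

The rate constants were set for the occasion; the result is computed.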